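**Retrosynthetic overview**

- Feature: ring A shares only the C4a–C8a bond with the pyranone ring and carries nothing except the adjacent oxygens on C6 and C7 (C5 and C8 are CH). Ring A is therefore cut at C4a–C5 and C8–C8a into a 2,3-dioxygenated butadiene and the C5=C6 bond of a 2-aryl-4-pyranone.
- The pyranone carbon that becomes C4a carries a benzenesulfinyl group. It activates the dienophile and then leaves as benzenesulfenic acid, so the double bond serves as an alkyne equivalent and one dehydrogenation gives the arene.
- The sulfinyl pyranone is assembled from (phenylsulfanyl)acetone, an amide acetal (future C8a) and 3,4,5-trimethoxybenzoyl chloride (ring B and C2), with the sulfur oxidised last; the diene comes from butane-2,3-dione.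
- The C6 and C7 hydroxyls are told apart at the end by acidity: benzyl on O7, methyl on O6, hydrogenolysis.
- Ring order: ring B is bought, the pyranone ring is built first, ring A is closed last on the pyranone.

Key step: step 5

Assumption: the enaminone double bond in 3 and 5 is drawn with the amino group trans to the acyl group (Z by the sequence rule); the geometry is lost at ring closure. Sulfoxide 7 is used as the racemate, because its sulfur centre is removed in step 5.

**Route**

Step 1
Reactants: 1 1-(phenylsulfanyl)propan-2-one; 2 N,N-dimethylformamide dimethyl acetal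
Product: 3 (Z)-4-(dimethylamino)-3-(phenylsulfanyl)but-3-en-2-one
Conditions: 2 (1.2 equiv), toluene, 80 °C
Reagents that add atoms: none
Why: Enaminone condensation of the amide acetal at the more acidic methylene between sulfur and carbonyl should give the push–pull alkene with loss of two molecules of methanol.

Step 2
Reactants: 3 (Z)-4-(dimethylamino)-3-(phenylsulfanyl)but-3-en-2-one; 4 3,4,5-trimethoxybenzoyl chloride
Product: 6 5-(phenylsulfanyl)-2-(3,4,5-trimethoxyphenyl)-4H-pyran-4-one, via aroylated enaminone 5 (not isolated)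
Conditions: LiHMDS (2.2 equiv), THF, −78 °C; 4, −78 → 0 °C; then 3 M aq. HCl, rt
Reagents that add atoms: none
Why: Kinetic deprotonation of the methyl group of the vinylogous amide and Claisen-type C-acylation give diketone 5 (the second equivalent of base takes up its acidic proton), and on acidification the enol oxygen adds to the aminomethylene carbon and expels dimethylamine (addition–elimination cyclocondensation to the 4-pyranone).

Step 3
Reactants: 6 5-(phenylsulfanyl)-2-(3,4,5-trimethoxyphenyl)-4H-pyran-4-one
Product: 7 racemic 5-(benzenesulfinyl)-2-(3,4,5-trimethoxyphenyl)-4H-pyran-4-one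
Conditions: mCPBA (1.0 equiv), CH2Cl2, −40 → 0 °C
Reagents that add atoms: 3-chloroperoxybenzoic acid, OOC(=O)c1cccc(Cl)c1
Why: Peracid oxidation of the sulfide stops at the sulfoxide with one equivalent at low temperature and leaves the electron-poor pyranone and the arene untouched; the sulfur centre forms as the racemate and is removed in step 5.

Step 4
Reactants: 8 butane-2,3-dione
Product: 9 2,3-bis(trimethylsilyloxy)buta-1,3-diene
Conditions: TMSOTf (2.2 equiv), Et3N (2.6 equiv), Et2O, 0 °C → rt; distillation
Reagents that add atoms: trimethylsilyl trifluoromethanesulfonate, C[Si](C)(C)OS(=O)(=O)C(F)(F)F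
Why: Soft enolisation with O-silylation of both carbonyl groups (silyl enol ether formation) should give the bis(silyloxy)diene.

Step 5
Reactants: 7 racemic 5-(benzenesulfinyl)-2-(3,4,5-trimethoxyphenyl)-4H-pyran-4-one; 9 2,3-bis(trimethylsilyloxy)buta-1,3-diene
Product: 11 2-(3,4,5-trimethoxyphenyl)-6,7-bis(trimethylsilyloxy)-5,8-dihydro-4H-chromen-4-one, via cis-fused sulfinyl cycloadduct 10 (not isolated)
Conditions: 9 (4 equiv), toluene, 110 °C, sealed tube, powdered 4 Å MS, Ar; concentrate, use crude or pass through Et3N-deactivated silica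
Reagents that add atoms: none
Why: Proposed new method: the C5=C6 bond of pyranone 7, made electron-poor by the C4 ketone and the sulfinyl group on C5, should take up the electron-rich diene 9 in a thermal normal-demand suprafacial [4+2] cycloaddition that forms C4a–C5 and C8–C8a (chromone numbering) and closes ring A as a six-membered carbocycle in one intermolecular cycloaddition. The closest known reaction types are Diels–Alder additions of oxygenated dienes to chromones bearing an electron-withdrawing group at C3 and the use of sulfinyl enones and sulfinyl quinones as alkyne equivalents; a monocyclic 4-pyranone has not been used in this role. The suprafacial addition fixes the cis ring fusion of adduct 10, so the sulfinyl group on C4a lies syn to the hydrogen on C8a, and the α-sulfinyl ketone should then lose benzenesulfenic acid by thermal syn-elimination, which restores the C4a=C8a bond of the vinylogous ester and removes both new carbon stereocentres and the sulfur stereocentre. The selectivity needed is reaction at C5=C6 and not at C2=C3, and it is secured by the double activation at C5, by the unsubstituted C6 terminus and by the aryl group that hinders and conjugatively stabilises C2=C3. Diene 9 is symmetrical, so there is no regiochemical question, and an elimination towards C5 instead of C8a would give a dihydro isomer that step 6 aromatises to the same arene.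

Step 6
Reactants: 11 2-(3,4,5-trimethoxyphenyl)-6,7-bis(trimethylsilyloxy)-5,8-dihydro-4H-chromen-4-one
Product: 13 6,7-dihydroxy-2-(3,4,5-trimethoxyphenyl)-4H-chromen-4-one, via 6,7-bis(trimethylsilyloxy)flavone 12 (not isolated)
Conditions: DDQ (1.05 equiv), toluene, 0 °C → rt; filter; then HCl (cat.), MeOH, rt; aq. Na2S2O4 wash
Reagents that add atoms: none
Why: DDQ dehydrogenation of the 1,4-cyclohexadiene (hydride abstraction from allylic C5 or C8, then proton loss) should give the arene while the silyl groups shield the catechol from over-oxidation, and acidic methanolysis then cleaves the two aryl silyl ethers.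

Step 7
Reactants: 13 6,7-dihydroxy-2-(3,4,5-trimethoxyphenyl)-4H-chromen-4-one
Product: 14 7-(benzyloxy)-6-hydroxy-2-(3,4,5-trimethoxyphenyl)-4H-chromen-4-one
Conditions: BnBr (1.05 equiv), K2CO3 (1.05 equiv), DMF, 0 °C → rt
Reagents that add atoms: benzyl bromide, BrCc1ccccc1
Why: Williamson etherification with one equivalent of weak base should go to the C7 hydroxyl, which is para to the C4 carbonyl (a vinylogous acid) and is therefore deprotonated first.

Step 8
Reactants: 14 7-(benzyloxy)-6-hydroxy-2-(3,4,5-trimethoxyphenyl)-4H-chromen-4-one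
Product: 15 7-(benzyloxy)-6-methoxy-2-(3,4,5-trimethoxyphenyl)-4H-chromen-4-one
Conditions: MeI (1.5 equiv), K2CO3 (2 equiv), acetone, 50 °C
Reagents that add atoms: methyl iodide, CI
Why: Williamson O-methylation of the only remaining phenol.

Step 9
Reactants: 15 7-(benzyloxy)-6-methoxy-2-(3,4,5-trimethoxyphenyl)-4H-chromen-4-one
Product: 16 Prosogerin D, 7-hydroxy-6-methoxy-2-(3,4,5-trimethoxyphenyl)-4H-chromen-4-one
Conditions: H2 (1 atm), Pd/C (10 wt%), EtOAc–MeOH, rt; stop after one equivalent of H2
Reagents that add atoms: none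
Why: Hydrogenolysis of the benzyl aryl ether over palladium on carbon is expected to be much faster than reduction of the aryl-conjugated C2=C3 bond of the flavone.

**Compound list**

1 | 1-(phenylsulfanyl)propan-2-one | CC(=O)CSc1ccccc1 | starting material
2 | N,N-dimethylformamide dimethyl acetal | COC(OC)N(C)C | starting material
3 | (Z)-4-(dimethylamino)-3-(phenylsulfanyl)but-3-en-2-one | CC(=O)/C(Sc1ccccc1)=C/N(C)C | intermediate
4 | 3,4,5-trimethoxybenzoyl chloride | COc1cc(C(Cl)=O)cc(OC)c1OC | starting material
5 | (Z)-5-(dimethylamino)-4-(phenylsulfanyl)-1-(3,4,5-trimethoxyphenyl)pent-4-ene-1,3-dione (present as its lithium enolate before acidification) | COc1cc(C(=O)CC(=O)/C(Sc2ccccc2)=C/N(C)C)cc(OC)c1OC | intermediate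
6 | 5-(phenylsulfanyl)-2-(3,4,5-trimethoxyphenyl)-4H-pyran-4-one | COc1cc(-c2cc(=O)c(Sc3ccccc3)co2)cc(OC)c1OC | intermediate
7 | racemic 5-(benzenesulfinyl)-2-(3,4,5-trimethoxyphenyl)-4H-pyran-4-one | COc1cc(-c2cc(=O)c(S(=O)c3ccccc3)co2)cc(OC)c1OC | intermediate
8 | butane-2,3-dione | CC(=O)C(C)=O | starting material
9 | 2,3-bis(trimethylsilyloxy)buta-1,3-diene | C=C(O[Si](C)(C)C)C(=C)O[Si](C)(C)C | intermediate
10 | racemic cis-fused 4a-(benzenesulfinyl)-2-(3,4,5-trimethoxyphenyl)-6,7-bis(trimethylsilyloxy)-4a,5,8,8a-tetrahydro-4H-chromen-4-one (sulfinyl on C4a syn to H on C8a; both sulfur epimers; one enantiomer drawn) | O=C1C=C(c2cc(OC)c(OC)c(OC)c2)O[C@@H]2CC(O[Si](C)(C)C)=C(O[Si](C)(C)C)C[C@]12S(=O)c1ccccc1 | intermediate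
11 | 2-(3,4,5-trimethoxyphenyl)-6,7-bis(trimethylsilyloxy)-5,8-dihydro-4H-chromen-4-one | COc1cc(-c2cc(=O)c3c(o2)CC(O[Si](C)(C)C)=C(O[Si](C)(C)C)C3)cc(OC)c1OC | intermediate
12 | 2-(3,4,5-trimethoxyphenyl)-6,7-bis(trimethylsilyloxy)-4H-chromen-4-one | COc1cc(-c2cc(=O)c3cc(O[Si](C)(C)C)c(O[Si](C)(C)C)cc3o2)cc(OC)c1OC | intermediate
13 | 6,7-dihydroxy-2-(3,4,5-trimethoxyphenyl)-4H-chromen-4-one | COc1cc(-c2cc(=O)c3cc(O)c(O)cc3o2)cc(OC)c1OC | intermediate
14 | 7-(benzyloxy)-6-hydroxy-2-(3,4,5-trimethoxyphenyl)-4H-chromen-4-one | COc1cc(-c2cc(=O)c3cc(O)c(OCc4ccccc4)cc3o2)cc(OC)c1OC | intermediate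
15 | 7-(benzyloxy)-6-methoxy-2-(3,4,5-trimethoxyphenyl)-4H-chromen-4-one | COc1cc(-c2cc(=O)c3cc(OC)c(OCc4ccccc4)cc3o2)cc(OC)c1OC | intermediate
16 | Prosogerin D | COc1cc2c(=O)cc(-c3cc(OC)c(OC)c(OC)c3)oc2cc1O | target

**Step count**

Total: 9 steps. Longest linear sequence: 8 steps (steps 1, 2, 3, 5, 6, 7, 8, 9); the diene branch (step 4) joins at step 5.

**Steps most likely to fail**

1. Step 5 (proposed new method). The pyranone double bond carries the ring oxygen as a donor and is part of a partly aromatic vinylogous ester, so the cycloaddition may be too slow. The diene could then be used up by hydrolysis, or by conjugate addition at C6 followed by opening of the pyranone ring. Fallback by known chemistry, setting out from 4 and coming back at 13: 1-(2,4,5-trihydroxyphenyl)ethan-1-one F1 (purchased) is benzylated at its two non-chelated hydroxyls (BnBr, K2CO3, acetone) to 1-[4,5-bis(benzyloxy)-2-hydroxyphenyl]ethan-1-one F2. Acylation of F2 with 4 in pyridine gives 2-acetyl-4,5-bis(benzyloxy)phenyl 3,4,5-trimethoxybenzoate F3. Baker–Venkataraman rearrangement (KOH, pyridine, 50 °C, then AcOH) gives 1-[4,5-bis(benzyloxy)-2-hydroxyphenyl]-3-(3,4,5-trimethoxyphenyl)propane-1,3-dione F4. Acid cyclodehydration (cat. H2SO4, AcOH, 80 °C) gives 6,7-bis(benzyloxy)-2-(3,4,5-trimethoxyphenyl)-4H-chromen-4-one F5, and hydrogenolysis (H2, Pd/C) gives 13.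

2. Step 7. The alkylation may discriminate poorly between the two phenols or run on to double benzylation. Fallback, setting out from 13 and coming back at 16: 13 is converted with NaH (2.2 equiv) in DMSO into disodium 4-oxo-2-(3,4,5-trimethoxyphenyl)-4H-chromene-6,7-diolate F6, and one equivalent of MeI is added. In the dianion the C6 oxide, whose charge is not delocalised into the C4 carbonyl, is the more nucleophilic site. It should be methylated first, so acidification gives 16 directly with no benzyl group to put on or take off.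

3. Step 2. O-acylation of the enolate or a second acylation of the diketone may compete with the wanted C-acylation. Fallback, setting out from 3 and coming back at 6: the lithium enolate of 3 (LiHMDS, THF, −78 °C, AcOH quench) is added to 3,4,5-trimethoxybenzaldehyde F7 to give racemic (Z)-5-(dimethylamino)-1-hydroxy-4-(phenylsulfanyl)-1-(3,4,5-trimethoxyphenyl)pent-4-en-3-one F8, an aldol addition with no O- versus C-ambiguity. Oxidation of the benzylic alcohol with IBX (EtOAc, 70 °C) gives diketone 5, which aqueous HCl closes to 6.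

**Further compounds**

F1 | step 5 | 1-(2,4,5-trihydroxyphenyl)ethan-1-one | CC(=O)c1cc(O)c(O)cc1O
F2 | step 5 | 1-[4,5-bis(benzyloxy)-2-hydroxyphenyl]ethan-1-one | CC(=O)c1cc(OCc2ccccc2)c(OCc2ccccc2)cc1O
F3 | step 5 | 2-acetyl-4,5-bis(benzyloxy)phenyl 3,4,5-trimethoxybenzoate | CC(=O)c1cc(OCc2ccccc2)c(OCc2ccccc2)cc1OC(=O)c1cc(OC)c(OC)c(OC)c1
F4 | step 5 | 1-[4,5-bis(benzyloxy)-2-hydroxyphenyl]-3-(3,4,5-trimethoxyphenyl)propane-1,3-dione | O=C(CC(=O)c1cc(OC)c(OC)c(OC)c1)c1cc(OCc2ccccc2)c(OCc2ccccc2)cc1O
F5 | step 5 | 6,7-bis(benzyloxy)-2-(3,4,5-trimethoxyphenyl)-4H-chromen-4-one | COc1cc(-c2cc(=O)c3cc(OCc4ccccc4)c(OCc4ccccc4)cc3o2)cc(OC)c1OC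
F6 | step 7 | disodium 4-oxo-2-(3,4,5-trimethoxyphenyl)-4H-chromene-6,7-diolate | COc1cc(-c2cc(=O)c3cc([O-])c([O-])cc3o2)cc(OC)c1OC.[Na+].[Na+]
F7 | step 2 | 3,4,5-trimethoxybenzaldehyde | COc1cc(C=O)cc(OC)c1OC
F8 | step 2 | racemic (Z)-5-(dimethylamino)-1-hydroxy-4-(phenylsulfanyl)-1-(3,4,5-trimethoxyphenyl)pent-4-en-3-one | COc1cc(C(O)CC(=O)/C(Sc2ccccc2)=C/N(C)C)cc(OC)c1OC
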